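**Retrosynthetic overview**

- The target is traced back to an N-Boc, O-silyl cis-decahydroquinolin-3-ol (late esterification with (E)-oct-2-enoic acid), and this to its 7-oxo derivative; the C7 carbonyl is a temporary activating group, removed by tosylhydrazone reduction.
- Key disconnection: C8–C8a (Mannich) together with N1–C8a (condensation). The bicyclic β-amino ketone comes from an open-chain amino keto aldehyde that is a mixture of epimers at the future C4a. Ring A (piperidine, N1–C8a) closes first and ring B (carbocycle, C8–C8a) second, in one pot.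
- Enabling feature: C8a is an N-bound methine flanked by C4a–H and the C8 methylene, and C7 is an unsubstituted ring B methylene. N1–C8a–C8–C7(=O) is therefore a β-amino ketone (Mannich) retron once C7 carries a carbonyl, and C4a, α to the iminium carbon, is epimerisable and can be funnelled into the cis ring fusion.
- The keto aldehyde comes (hydroboration, oxidation) from a 1,1-disubstituted alkene bearing a methyl ketone. That comes from a Rh-catalysed asymmetric 1,4-addition (sets C5) of an alkenylboronate [N-Boc-L-alaninal (C2), chelate-controlled 2-bromoallylation (C3)] to an E-enone [(R)-2-propyloxirane (C5′), pentenyl Grignard, cross-metathesis].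

Key step: step 10

Remark on the chemistry: locants follow the decahydroquinoline numbering of the target (N1, C2, C3, C4, C4a, C5–C8, C8a; side-chain carbinol C5′). The aldehyde-bearing carbon (future C4a) is deliberately carried as an epimeric mixture because it is reset in the key step. All starting materials are taken as commercially available.

**Route**

Step 1
Reactants: 1 5-bromopent-1-ene; 2 (R)-2-propyloxirane
Product: 4 (R)-dec-9-en-4-ol, via Grignard reagent 3 (not isolated)
Conditions: Mg, THF, rt; then CuBr·SMe2 (10 mol %), 2, −40 to 0 °C; aq. NH4Cl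
Reagents that add atoms: none
Why: Copper-catalysed Grignard opening of a terminal epoxide (SN2 at the unsubstituted carbon) should leave the carbinol stereocentre of 2 untouched, so the (R)-configuration of C5′ is bought in.

Step 2
Reactants: 4 (R)-dec-9-en-4-ol
Product: 5 (R)-tert-butyl(dec-9-en-4-yloxy)diphenylsilane
Conditions: TBDPSCl, imidazole, DMF, rt
Reagents that add atoms: tert-butyl(chloro)diphenylsilane, CC(C)(C)[Si](Cl)(c1ccccc1)c1ccccc1
Why: Imidazole-promoted silyl ether formation; the TBDPS ether is chosen because it should survive SnCl4-free Lewis-acid-free handling and the aqueous TFA of step 10.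

Step 3
Reactants: 5 (R)-tert-butyl(dec-9-en-4-yloxy)diphenylsilane; 6 but-3-en-2-one
Product: 7 (R,E)-9-[(tert-butyldiphenylsilyl)oxy]dodec-3-en-2-one
Conditions: second-generation Hoveyda–Grubbs catalyst (3 mol %), 6 (3 equiv), CH2Cl2, 40 °C
Reagents that add atoms: none
Why: Olefin cross-metathesis of a terminal alkene with an electron-poor vinyl ketone should be selective for the cross product and for the E-enone.

Step 4
Reactants: 8 tert-butyl N-[(2S)-1-oxopropan-2-yl]carbamate (N-Boc-L-alaninal); 9 (2-bromoprop-2-en-1-yl)trimethylsilane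
Product: 10 tert-butyl N-[(2S,3S)-5-bromo-3-hydroxyhex-5-en-2-yl]carbamate
Conditions: SnCl4 (1.1 equiv), CH2Cl2, −78 °C (8 precomplexed, then 9); aq. NaHCO3
Reagents that add atoms: none
Why: Hosomi–Sakurai allylation under Cram-chelate control: SnCl4 bridges carbamate and aldehyde, and the allylsilane should attack the face anti to the methyl group, giving the syn (2S,3S) amino alcohol (C3 of the target).

Step 5
Reactants: 10 tert-butyl N-[(2S,3S)-5-bromo-3-hydroxyhex-5-en-2-yl]carbamate
Product: 11 tert-butyl (4S,5S)-5-(2-bromoprop-2-en-1-yl)-2,2,4-trimethyl-1,3-oxazolidine-3-carboxylate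
Conditions: 2,2-dimethoxypropane, BF3·OEt2 (cat.), acetone, rt
Reagents that add atoms: 2,2-dimethoxypropane, COC(C)(C)OC
Why: N,O-acetalisation of a syn amino alcohol to the unstrained trans-oxazolidine should mask N–H and O–H in one operation, so that the later aldehyde stays open-chain.

Step 6
Reactants: 11 tert-butyl (4S,5S)-5-(2-bromoprop-2-en-1-yl)-2,2,4-trimethyl-1,3-oxazolidine-3-carboxylate
Product: 12 tert-butyl (4S,5S)-2,2,4-trimethyl-5-[2-(4,4,5,5-tetramethyl-1,3,2-dioxaborolan-2-yl)prop-2-en-1-yl]-1,3-oxazolidine-3-carboxylate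
Conditions: B2pin2, PdCl2(PPh3)2 (3 mol %), PPh3 (6 mol %), KOPh, toluene, 50 °C
Reagents that add atoms: bis(pinacolato)diboron, CC1(C)OB(OC1(C)C)B1OC(C)(C)C(C)(C)O1
Why: Miyaura borylation of a 1-alkenyl bromide with phenoxide base should give the 1,1-disubstituted alkenylboronate without touching the carbamate.

Step 7
Reactants: 7 (R,E)-9-[(tert-butyldiphenylsilyl)oxy]dodec-3-en-2-one; 12 tert-butyl (4S,5S)-2,2,4-trimethyl-5-[2-(4,4,5,5-tetramethyl-1,3,2-dioxaborolan-2-yl)prop-2-en-1-yl]-1,3-oxazolidine-3-carboxylate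
Product: 13 tert-butyl (4S,5S)-5-{(3R,8R)-8-[(tert-butyldiphenylsilyl)oxy]-2-methylidene-3-(2-oxopropyl)undecyl}-2,2,4-trimethyl-1,3-oxazolidine-3-carboxylate
Conditions: [RhCl(C2H4)2]2 (2.5 mol %), (S)-BINAP (6 mol %), KOH (0.5 equiv), 1,4-dioxane/H2O (10:1), 60 °C
Reagents that add atoms: none
Why: Rh-catalysed asymmetric 1,4-addition of an alkenylboron reagent (Hayashi–Miyaura reaction): the (S)-BINAP–Rh–alkenyl species should add to the Si face at the α-carbon of the E-enone (ligand control, remote stereocentres play no part), creating the R-configured carbon that becomes C5.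

Step 8
Reactants: 13 tert-butyl (4S,5S)-5-{(3R,8R)-8-[(tert-butyldiphenylsilyl)oxy]-2-methylidene-3-(2-oxopropyl)undecyl}-2,2,4-trimethyl-1,3-oxazolidine-3-carboxylate
Product: 15 tert-butyl (4S,5S)-5-{(3R,8R)-8-[(tert-butyldiphenylsilyl)oxy]-2-(hydroxymethyl)-3-(2-hydroxypropyl)undecyl}-2,2,4-trimethyl-1,3-oxazolidine-3-carboxylate (mixture of diastereomers at the two new centres), via bis-9-BBN adduct 14 (not isolated)
Conditions: 9-BBN dimer (3.5 equiv B–H), THF, 0 to 60 °C; then NaOH (3 M), H2O2 (30 %), 0 °C to rt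
Reagents that add atoms: hydrogen peroxide, OO
Why: Anti-Markovnikov hydroboration–oxidation of the 1,1-disubstituted alkene, with concurrent borane reduction of the ketone so that no chemoselectivity is needed; the two new centres need no control because one is re-oxidised in step 9 and the other is reset in step 10.

Step 9
Reactants: 15 tert-butyl (4S,5S)-5-{(3R,8R)-8-[(tert-butyldiphenylsilyl)oxy]-2-(hydroxymethyl)-3-(2-hydroxypropyl)undecyl}-2,2,4-trimethyl-1,3-oxazolidine-3-carboxylate
Product: 16 tert-butyl (4S,5S)-5-{(3R,8R)-8-[(tert-butyldiphenylsilyl)oxy]-2-formyl-3-(2-oxopropyl)undecyl}-2,2,4-trimethyl-1,3-oxazolidine-3-carboxylate (mixture of C-2 epimers of the undecyl chain)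
Conditions: Dess–Martin periodinane (3 equiv), NaHCO3, CH2Cl2, 0 °C to rt; used crude
Reagents that add atoms: none
Why: Dess–Martin oxidation of the primary and the secondary alcohol in one operation should give the 1,5-keto aldehyde under non-epimerising, non-aldolising conditions.

Step 10
Reactants: 16 tert-butyl (4S,5S)-5-{(3R,8R)-8-[(tert-butyldiphenylsilyl)oxy]-2-formyl-3-(2-oxopropyl)undecyl}-2,2,4-trimethyl-1,3-oxazolidine-3-carboxylate
Product: 19 (2S,3S,4aR,5R,8aS)-5-{(5R)-5-[(tert-butyldiphenylsilyl)oxy]octyl}-3-hydroxy-2-methyloctahydroquinolin-7(1H)-one, via amino keto aldehyde 17 (not isolated), via cyclic imine 18 (not isolated)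
Conditions: TFA/CH2Cl2/H2O (30:65:5), 0 °C to rt; concentrate; AcOH/MeCN (1:10, 0.01 M), 50 °C; aq. NaHCO3
Reagents that add atoms: none
Why: Aqueous TFA removes the N,O-isopropylidene and Boc groups, and the primary amine condenses with the aldehyde carbon (future C8a) to a six-membered cyclic iminium ion (ring A, N1–C8a, 6-exo-trig addition then dehydration) rather than an eight-membered ketimine; the enol of the methyl ketone then adds through its terminal carbon (C8) to the iminium carbon and closes ring B by the C8–C8a bond in a 6-(enolendo)-exo-trig Mannich cyclisation. The closest known reaction type is the acid-mediated intramolecular Mannich cyclisation of a cyclic iminium ion with a tethered ketone to a fused β-amino ketone, including equilibration of the centre α to the iminium carbon. C8a should be set by stereoelectronically preferred axial attack on the half-chair iminium that keeps the C2 methyl pseudo-equatorial (C3–OH pseudo-axial), which places C8 trans to the methyl group. C4a is set dynamically: iminium–enamine tautomerism (N1–C8a=C4a) interconverts both epimers of 16, and only the 4aR epimer can reach the axial trajectory from an equatorial tether through a chair-like ring B transition state with the pre-set 5R side chain equatorial, which gives the cis ring fusion. The step needs condensation before aldol chemistry (secured by fast six-membered imine formation), use of the CH3 enol only (attack through C6 would form a four-membered ring), and kinetic control (mild acid, high dilution, immediate N-protection in step 11).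

Step 11
Reactants: 19 (2S,3S,4aR,5R,8aS)-5-{(5R)-5-[(tert-butyldiphenylsilyl)oxy]octyl}-3-hydroxy-2-methyloctahydroquinolin-7(1H)-one
Product: 20 tert-butyl (2S,3S,4aR,5R,8aS)-5-{(5R)-5-[(tert-butyldiphenylsilyl)oxy]octyl}-3-hydroxy-2-methyl-7-oxooctahydroquinoline-1(2H)-carboxylate
Conditions: Boc2O (3 equiv), Et3N, CH2Cl2, rt to 40 °C
Reagents that add atoms: di-tert-butyl dicarbonate, CC(C)(C)OC(=O)OC(=O)OC(C)(C)C
Why: Carbamate formation on the secondary amine (no DMAP, so the hindered axial alcohol stays free) should block retro-Mannich and retro-aza-Michael pathways of the β-amino ketone.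

Step 12
Reactants: 20 tert-butyl (2S,3S,4aR,5R,8aS)-5-{(5R)-5-[(tert-butyldiphenylsilyl)oxy]octyl}-3-hydroxy-2-methyl-7-oxooctahydroquinoline-1(2H)-carboxylate
Product: 22 tert-butyl (2S,3S,4aR,5R,8aS)-5-{(5R)-5-[(tert-butyldiphenylsilyl)oxy]octyl}-3-hydroxy-2-methyloctahydroquinoline-1(2H)-carboxylate, via tosylhydrazone 21 (not isolated)
Conditions: TsNHNH2, MeOH, 50 °C; concentrate; catecholborane (3 equiv), CHCl3, 0 °C; then NaOAc·3H2O, reflux
Reagents that add atoms: none
Why: Tosylhydrazone formation and hydride reduction (Caglioti-type deoxygenation) should remove the temporary C7 carbonyl of an unhindered cyclohexanone under mild conditions without touching any stereocentre.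

Step 13
Reactants: 22 tert-butyl (2S,3S,4aR,5R,8aS)-5-{(5R)-5-[(tert-butyldiphenylsilyl)oxy]octyl}-3-hydroxy-2-methyloctahydroquinoline-1(2H)-carboxylate; 23 (E)-oct-2-enoic acid
Product: 24 tert-butyl (2S,3S,4aR,5R,8aS)-5-{(5R)-5-[(tert-butyldiphenylsilyl)oxy]octyl}-2-methyl-3-{[(2E)-oct-2-enoyl]oxy}octahydroquinoline-1(2H)-carboxylate
Conditions: DCC, DMAP, CH2Cl2, 0 °C to rt
Reagents that add atoms: none
Why: Steglich esterification of the only free hydroxyl group (N and the side-chain oxygen are protected) should proceed with retention at C3 and without isomerising the E-enoate.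

Step 14
Reactants: 24 tert-butyl (2S,3S,4aR,5R,8aS)-5-{(5R)-5-[(tert-butyldiphenylsilyl)oxy]octyl}-2-methyl-3-{[(2E)-oct-2-enoyl]oxy}octahydroquinoline-1(2H)-carboxylate
Product: 25 tert-butyl (2S,3S,4aR,5R,8aS)-5-[(5R)-5-hydroxyoctyl]-2-methyl-3-{[(2E)-oct-2-enoyl]oxy}octahydroquinoline-1(2H)-carboxylate
Conditions: HF·pyridine, pyridine, THF, 0 °C to rt
Reagents that add atoms: none
Why: Fluoride-mediated desilylation under buffered acidic conditions should free the side-chain alcohol while the nitrogen is still protected, so no O-to-N acyl shift can occur.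

Step 15
Reactants: 25 tert-butyl (2S,3S,4aR,5R,8aS)-5-[(5R)-5-hydroxyoctyl]-2-methyl-3-{[(2E)-oct-2-enoyl]oxy}octahydroquinoline-1(2H)-carboxylate
Product: 26 (2S,3S,4aR,5R,8aS)-5-[(5R)-5-hydroxyoctyl]-2-methyldecahydroquinolin-3-yl (2E)-oct-2-enoate
Conditions: TFA/CH2Cl2 (1:4), 0 °C; cold aq. NaHCO3 work-up
Reagents that add atoms: none
Why: Acidolysis of the Boc carbamate should leave the enoate ester and the secondary alcohol intact and release the target as the free base after brief cold neutralisation.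

**Compound list**

1 | 5-bromopent-1-ene | C=CCCCBr | starting material
2 | (R)-2-propyloxirane | CCC[C@@H]1CO1 | starting material
3 | pent-4-en-1-ylmagnesium bromide | C=CCCC[Mg]Br | intermediate
4 | (R)-dec-9-en-4-ol | C=CCCCC[C@H](O)CCC | intermediate
5 | (R)-tert-butyl(dec-9-en-4-yloxy)diphenylsilane | C=CCCCC[C@H](O[Si](c1ccccc1)(c1ccccc1)C(C)(C)C)CCC | intermediate
6 | but-3-en-2-one | CC(=O)C=C | starting material
7 | (R,E)-9-[(tert-butyldiphenylsilyl)oxy]dodec-3-en-2-one | CC(=O)/C=C/CCCC[C@H](O[Si](c1ccccc1)(c1ccccc1)C(C)(C)C)CCC | intermediate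
8 | tert-butyl N-[(2S)-1-oxopropan-2-yl]carbamate | C[C@H](NC(=O)OC(C)(C)C)C=O | starting material
9 | (2-bromoprop-2-en-1-yl)trimethylsilane | C=C(Br)C[Si](C)(C)C | starting material
10 | tert-butyl N-[(2S,3S)-5-bromo-3-hydroxyhex-5-en-2-yl]carbamate | C[C@H](NC(=O)OC(C)(C)C)[C@@H](O)CC(Br)=C | intermediate
11 | tert-butyl (4S,5S)-5-(2-bromoprop-2-en-1-yl)-2,2,4-trimethyl-1,3-oxazolidine-3-carboxylate | C[C@@H]1N(C(=O)OC(C)(C)C)C(C)(C)O[C@H]1CC(Br)=C | intermediate
12 | tert-butyl (4S,5S)-2,2,4-trimethyl-5-[2-(4,4,5,5-tetramethyl-1,3,2-dioxaborolan-2-yl)prop-2-en-1-yl]-1,3-oxazolidine-3-carboxylate | C[C@@H]1N(C(=O)OC(C)(C)C)C(C)(C)O[C@H]1CC(=C)B1OC(C)(C)C(C)(C)O1 | intermediate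
13 | tert-butyl (4S,5S)-5-{(3R,8R)-8-[(tert-butyldiphenylsilyl)oxy]-2-methylidene-3-(2-oxopropyl)undecyl}-2,2,4-trimethyl-1,3-oxazolidine-3-carboxylate | CC(=O)C[C@@H](CCCC[C@H](O[Si](c1ccccc1)(c1ccccc1)C(C)(C)C)CCC)C(=C)C[C@@H]1OC(C)(C)N(C(=O)OC(C)(C)C)[C@H]1C | intermediate
14 | bis-9-BBN adduct of 13 (B-alkyl at the new CH2, O-boryl at the reduced ketone; two new centres unspecified) | CC(OB1C2CCCC1CCC2)C[C@@H](CCCC[C@H](O[Si](c1ccccc1)(c1ccccc1)C(C)(C)C)CCC)C(CB1C2CCCC1CCC2)C[C@@H]1OC(C)(C)N(C(=O)OC(C)(C)C)[C@H]1C | intermediate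
15 | tert-butyl (4S,5S)-5-{(3R,8R)-8-[(tert-butyldiphenylsilyl)oxy]-2-(hydroxymethyl)-3-(2-hydroxypropyl)undecyl}-2,2,4-trimethyl-1,3-oxazolidine-3-carboxylate (two centres unspecified) | CC(O)C[C@@H](CCCC[C@H](O[Si](c1ccccc1)(c1ccccc1)C(C)(C)C)CCC)C(CO)C[C@@H]1OC(C)(C)N(C(=O)OC(C)(C)C)[C@H]1C | intermediate
16 | tert-butyl (4S,5S)-5-{(3R,8R)-8-[(tert-butyldiphenylsilyl)oxy]-2-formyl-3-(2-oxopropyl)undecyl}-2,2,4-trimethyl-1,3-oxazolidine-3-carboxylate (formyl-bearing centre unspecified) | CC(=O)C[C@@H](CCCC[C@H](O[Si](c1ccccc1)(c1ccccc1)C(C)(C)C)CCC)C(C=O)C[C@@H]1OC(C)(C)N(C(=O)OC(C)(C)C)[C@H]1C | intermediate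
17 | (3R,8R)-2-[(2S,3S)-3-amino-2-hydroxybutyl]-8-[(tert-butyldiphenylsilyl)oxy]-3-(2-oxopropyl)undecanal (C-2 unspecified) | CC(=O)C[C@@H](CCCC[C@H](O[Si](c1ccccc1)(c1ccccc1)C(C)(C)C)CCC)C(C=O)C[C@H](O)[C@H](C)N | intermediate
18 | (4R,9R)-9-[(tert-butyldiphenylsilyl)oxy]-4-[(5S,6S)-5-hydroxy-6-methyl-3,4,5,6-tetrahydropyridin-3-yl]dodecan-2-one (ring C-3 unspecified) | C[C@@H]1N=CC(C[C@@H]1O)[C@H](CCCC[C@H](O[Si](c2ccccc2)(c2ccccc2)C(C)(C)C)CCC)CC(C)=O | intermediate
19 | (2S,3S,4aR,5R,8aS)-5-{(5R)-5-[(tert-butyldiphenylsilyl)oxy]octyl}-3-hydroxy-2-methyloctahydroquinolin-7(1H)-one | O[C@H]1C[C@@H]2[C@H](CCCC[C@H](O[Si](c3ccccc3)(c3ccccc3)C(C)(C)C)CCC)CC(=O)C[C@@H]2N[C@H]1C | intermediate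
20 | tert-butyl (2S,3S,4aR,5R,8aS)-5-{(5R)-5-[(tert-butyldiphenylsilyl)oxy]octyl}-3-hydroxy-2-methyl-7-oxooctahydroquinoline-1(2H)-carboxylate | O[C@H]1C[C@@H]2[C@H](CCCC[C@H](O[Si](c3ccccc3)(c3ccccc3)C(C)(C)C)CCC)CC(=O)C[C@@H]2N(C(=O)OC(C)(C)C)[C@H]1C | intermediate
21 | 7-(4-methylbenzenesulfonylhydrazone) of 20 | O[C@H]1C[C@@H]2[C@H](CCCC[C@H](O[Si](c3ccccc3)(c3ccccc3)C(C)(C)C)CCC)CC(=NNS(=O)(=O)c3ccc(C)cc3)C[C@@H]2N(C(=O)OC(C)(C)C)[C@H]1C | intermediate
22 | tert-butyl (2S,3S,4aR,5R,8aS)-5-{(5R)-5-[(tert-butyldiphenylsilyl)oxy]octyl}-3-hydroxy-2-methyloctahydroquinoline-1(2H)-carboxylate | O[C@H]1C[C@@H]2[C@H](CCCC[C@H](O[Si](c3ccccc3)(c3ccccc3)C(C)(C)C)CCC)CCC[C@@H]2N(C(=O)OC(C)(C)C)[C@H]1C | intermediate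
23 | (E)-oct-2-enoic acid | CCCCC/C=C/C(=O)O | starting material
24 | tert-butyl (2S,3S,4aR,5R,8aS)-5-{(5R)-5-[(tert-butyldiphenylsilyl)oxy]octyl}-2-methyl-3-{[(2E)-oct-2-enoyl]oxy}octahydroquinoline-1(2H)-carboxylate | CCCCC/C=C/C(=O)O[C@H]1C[C@@H]2[C@H](CCCC[C@H](O[Si](c3ccccc3)(c3ccccc3)C(C)(C)C)CCC)CCC[C@@H]2N(C(=O)OC(C)(C)C)[C@H]1C | intermediate
25 | tert-butyl (2S,3S,4aR,5R,8aS)-5-[(5R)-5-hydroxyoctyl]-2-methyl-3-{[(2E)-oct-2-enoyl]oxy}octahydroquinoline-1(2H)-carboxylate | CCCCC/C=C/C(=O)O[C@H]1C[C@@H]2[C@H](CCCC[C@H](O)CCC)CCC[C@@H]2N(C(=O)OC(C)(C)C)[C@H]1C | intermediate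
26 | (2S,3S,4aR,5R,8aS)-5-[(5R)-5-hydroxyoctyl]-2-methyldecahydroquinolin-3-yl (2E)-oct-2-enoate | CCCCC/C=C/C(=O)O[C@H]1C[C@@H]2[C@H](CCCC[C@H](O)CCC)CCC[C@@H]2N[C@H]1C | target

**Step count**

Total: 15 steps. Longest linear sequence: 12 steps (steps 1–3 then 7–15; the branch of steps 4–6 then 7–15 is equally long).

**Three steps most likely to fail**

1. Step 10 (key cascade). What may go wrong: acid-catalysed intramolecular aldol condensation of the keto aldehyde may compete with imine formation; the enol may attack the iminium ion with insufficient axial preference, giving trans-fused or 2,8a-cis isomers; prolonged acid may erode the silyl ether. Fallback: separate the two ring closures and change the activation of the carbon nucleophile from an acid-derived enol to a catalytic enamine. It sets out from 16: brief TFA/CH2Cl2/H2O treatment and NaHCO3 work-up should give cyclic imine 18, now isolated. The appropriate enantiomer of proline (30 mol %) in DMSO at rt should then effect the enamine-mediated intramolecular Mannich reaction known for cyclic imines and methyl ketones, returning to the route at 19. No compound outside the list is made (entry F0).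

2. Step 7 (asymmetric 1,4-addition). What may go wrong: slow transmetalation and protodeboronation of the hindered 1,1-disubstituted alkenylboronate, and incomplete facial discrimination on the acyclic enone. Fallback: auxiliary-controlled cuprate conjugate addition, setting out from 5 and 11 and returning at 13.
   - Cross-metathesis of 5 with (S)-3-acryloyl-4-phenyl-1,3-oxazolidin-2-one F1 (from commercial (S)-4-phenyloxazolidin-2-one, n-BuLi and acryloyl chloride; second-generation Hoveyda–Grubbs catalyst, CH2Cl2, 40 °C) should give (S)-3-{(2E,8R)-8-[(tert-butyldiphenylsilyl)oxy]undec-2-enoyl}-4-phenyl-1,3-oxazolidin-2-one F2.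
   - Bromide 11 would be converted with Mg in THF into the alkenylmagnesium bromide F3.
   - CuBr·SMe2-mediated addition of F3 to F2 (THF/Me2S, −40 °C) should give the adduct (S)-3-[(3R,8R)-3-{3-[(4S,5S)-3-(tert-butoxycarbonyl)-2,2,4-trimethyl-1,3-oxazolidin-5-yl]prop-1-en-2-yl}-8-[(tert-butyldiphenylsilyl)oxy]undecanoyl]-4-phenyl-1,3-oxazolidin-2-one F4, by attack on the chelated s-cis enoyl imide anti to the phenyl group (3R).
   - Transamidation with MeNH(OMe)·HCl/AlMe3 should give the Weinreb amide F5, and MeMgBr (THF, 0 °C) returns to 13.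

3. Step 4 (chelate-controlled 2-bromoallylation). What may go wrong: the bromine-deactivated allylsilane may add slowly, so that long contact with SnCl4 erodes chelation control, epimerises the α-amino aldehyde or cleaves the Boc group. Fallback: use the parent, more nucleophilic allylsilane and install the boron handle afterwards, setting out from 8 and returning at 12.
   - Allyltrimethylsilane/SnCl4 (CH2Cl2, −78 °C, same Cram-chelate control) should give tert-butyl N-[(2S,3S)-3-hydroxyhex-5-en-2-yl]carbamate F6.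
   - 2,2-Dimethoxypropane/BF3·OEt2 should give tert-butyl (4S,5S)-2,2,4-trimethyl-5-(prop-2-en-1-yl)-1,3-oxazolidine-3-carboxylate F7.
   - Tsuji–Wacker oxidation (PdCl2, CuCl, O2, DMF/H2O) should give tert-butyl (4S,5S)-2,2,4-trimethyl-5-(2-oxopropyl)-1,3-oxazolidine-3-carboxylate F8.
   - Kinetic enolisation at the methyl group (KHMDS, THF, −78 °C) and PhNTf2 should give tert-butyl (4S,5S)-2,2,4-trimethyl-5-{2-[(trifluoromethanesulfonyl)oxy]prop-2-en-1-yl}-1,3-oxazolidine-3-carboxylate F9.
   - Miyaura borylation (B2pin2, PdCl2(PPh3)2, PPh3, KOPh, toluene, 50 °C) returns to 12.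

**Further compounds**

F0 | step 10 | none | none
F1 | step 7 | (S)-3-acryloyl-4-phenyl-1,3-oxazolidin-2-one | C=CC(=O)N1[C@@H](c2ccccc2)COC1=O
F2 | step 7 | (S)-3-{(2E,8R)-8-[(tert-butyldiphenylsilyl)oxy]undec-2-enoyl}-4-phenyl-1,3-oxazolidin-2-one | O=C1OC[C@H](c2ccccc2)N1C(=O)/C=C/CCCC[C@H](O[Si](c1ccccc1)(c1ccccc1)C(C)(C)C)CCC
F3 | step 7 | {3-[(4S,5S)-3-(tert-butoxycarbonyl)-2,2,4-trimethyl-1,3-oxazolidin-5-yl]prop-1-en-2-yl}magnesium bromide | C[C@@H]1N(C(=O)OC(C)(C)C)C(C)(C)O[C@H]1CC(=C)[Mg]Br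
F4 | step 7 | (S)-3-[(3R,8R)-3-{3-[(4S,5S)-3-(tert-butoxycarbonyl)-2,2,4-trimethyl-1,3-oxazolidin-5-yl]prop-1-en-2-yl}-8-[(tert-butyldiphenylsilyl)oxy]undecanoyl]-4-phenyl-1,3-oxazolidin-2-one | O=C1OC[C@H](c2ccccc2)N1C(=O)C[C@@H](CCCC[C@H](O[Si](c1ccccc1)(c1ccccc1)C(C)(C)C)CCC)C(=C)C[C@@H]1OC(C)(C)N(C(=O)OC(C)(C)C)[C@H]1C
F5 | step 7 | tert-butyl (4S,5S)-5-{(3R,8R)-8-[(tert-butyldiphenylsilyl)oxy]-3-{2-[methoxy(methyl)amino]-2-oxoethyl}-2-methylideneundecyl}-2,2,4-trimethyl-1,3-oxazolidine-3-carboxylate | CON(C)C(=O)C[C@@H](CCCC[C@H](O[Si](c1ccccc1)(c1ccccc1)C(C)(C)C)CCC)C(=C)C[C@@H]1OC(C)(C)N(C(=O)OC(C)(C)C)[C@H]1C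
F6 | step 4 | tert-butyl N-[(2S,3S)-3-hydroxyhex-5-en-2-yl]carbamate | C[C@H](NC(=O)OC(C)(C)C)[C@@H](O)CC=C
F7 | step 4 | tert-butyl (4S,5S)-2,2,4-trimethyl-5-(prop-2-en-1-yl)-1,3-oxazolidine-3-carboxylate | C[C@@H]1N(C(=O)OC(C)(C)C)C(C)(C)O[C@H]1CC=C
F8 | step 4 | tert-butyl (4S,5S)-2,2,4-trimethyl-5-(2-oxopropyl)-1,3-oxazolidine-3-carboxylate | C[C@@H]1N(C(=O)OC(C)(C)C)C(C)(C)O[C@H]1CC(C)=O
F9 | step 4 | tert-butyl (4S,5S)-2,2,4-trimethyl-5-{2-[(trifluoromethanesulfonyl)oxy]prop-2-en-1-yl}-1,3-oxazolidine-3-carboxylate | C[C@@H]1N(C(=O)OC(C)(C)C)C(C)(C)O[C@H]1CC(=C)OS(=O)(=O)C(F)(F)F
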